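**Plan**
Cuts, in retrosynthetic order: the aryl silyl ether, the acetate and allylic C–O bonds of the side chain, the C3–O angelate bond, then the C3–O bond itself (back to C3–Si and then C3–H); the O1–C2 bond goes back to a phenol and an epoxide, and the aryl–CH2 bond to Friedel–Crafts prenylation of 2,4-dihydroxyacetophenone.
Forward: prenylation, protection, Shi epoxidation, 5-exo closure of the dihydrofuran ring, O-silylation of the tertiary alcohol, iridium-catalysed C3–H silylation (temporary oxasilolane ring), oxidation to the cis-1,3-diol, angeloylation, dehydration, allylic hydroxylation, acetylation, desilylation.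
Enabling feature: the C3–H of the dihydrofuran ring is gamma to the oxygen on C1' of the C2 side chain, and the C3 oxygen of the target is cis to that side chain, so a five-membered ring Si–O–C1'–C2–C3 can deliver it.
Stereochemistry: C2 comes from the Shi epoxide (inverted on ring closure); C3 comes from C2 through the cis-fused silicon ring and stereoretentive C–Si oxidation; the Z alkene enters with angelic acid.

Key step: step 8

Remark: positions are numbered as in benzofuran (O1, C2, C3, C3a, C4–C7, C7a; C1' is the side-chain carbon on C2); the C2 descriptor switches between S and R along the route only because CIP priorities change, not the geometry.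

**Step 1**
Reactants: 1 2,4-dihydroxyacetophenone; 2 2-methylbut-3-en-2-ol
Product: 3 1-[2,4-dihydroxy-5-(3-methylbut-2-en-1-yl)phenyl]ethan-1-one
Conditions: BF3·OEt2 (0.5 equiv), dioxane, rt
Reagents that add atoms: none
Why: Friedel–Crafts prenylation through the dimethylallyl cation should go mainly to C5, which is para to the chelated 2-hydroxyl, ortho to the 4-hydroxyl and less hindered than C3 between the two hydroxyls, and this substrate–reagent pair is a known entry to the 5-prenyl ketone.

**Step 2**
Reactants: 3 1-[2,4-dihydroxy-5-(3-methylbut-2-en-1-yl)phenyl]ethan-1-one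
Product: 4 1-[2,4-bis(tert-butyldimethylsilyloxy)-5-(3-methylbut-2-en-1-yl)phenyl]ethan-1-one
Conditions: t-BuMe2SiCl (2.6 equiv), imidazole, DMF, 40 °C
Reagents that add atoms: tert-butyldimethylsilyl chloride, CC(C)(C)[Si](C)(C)Cl
Why: Standard silylation of both phenols (the chelated one needs the excess and gentle warming) removes the oxidisable phenols before the dioxirane step and frees the carbonyl from its hydrogen bond for ketalisation.

**Step 3**
Reactants: 4 1-[2,4-bis(tert-butyldimethylsilyloxy)-5-(3-methylbut-2-en-1-yl)phenyl]ethan-1-one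
Product: 5 2-[2,4-bis(tert-butyldimethylsilyloxy)-5-(3-methylbut-2-en-1-yl)phenyl]-2-methyl-1,3-dioxolane
Conditions: (Me3SiOCH2)2 (3 equiv), Me3SiOTf (5 mol%), CH2Cl2, −78 → −20 °C; pyridine quench
Reagents that add atoms: 1,2-bis(trimethylsilyloxy)ethane, C[Si](C)(C)OCCO[Si](C)(C)C
Why: Silyl-triflate-catalysed ketalisation with the bis-silyl ether of glycol runs aprotically at low temperature, where hindered electron-rich aryl ketones still react and the aryl silyl ethers and the alkene are left alone, and the ketal hides the carbonyl from later iridium-catalysed hydrosilylation.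

**Step 4**
Reactants: 5 2-[2,4-bis(tert-butyldimethylsilyloxy)-5-(3-methylbut-2-en-1-yl)phenyl]-2-methyl-1,3-dioxolane
Product: 6 2-[2,4-bis(tert-butyldimethylsilyloxy)-5-{[(2R)-3,3-dimethyloxiran-2-yl]methyl}phenyl]-2-methyl-1,3-dioxolane
Conditions: D-fructose-derived Shi ketone (0.3 equiv), Oxone (2KHSO5·KHSO4·K2SO4), K2CO3, Bu4NHSO4 (cat.), MeCN/CH2(OMe)2/aq Na2B4O7 buffer (pH about 10.5), 0 °C
Reagents that add atoms: potassium peroxymonosulfate (active part of Oxone), [K+].[O-]S(=O)(=O)OO
Why: Shi asymmetric epoxidation, in which the chiral dioxirane adds oxygen through a spiro transition state to the face that gives the (R)-oxirane (the usual sense for trisubstituted alkenes with this ketone), while arene, silyl ethers and ketal are inert at this pH and temperature.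

**Step 5**
Reactants: 6 2-[2,4-bis(tert-butyldimethylsilyloxy)-5-{[(2R)-3,3-dimethyloxiran-2-yl]methyl}phenyl]-2-methyl-1,3-dioxolane
Product: 8 (2S)-2-(2-hydroxypropan-2-yl)-5-(2-methyl-1,3-dioxolan-2-yl)-2,3-dihydro-1-benzofuran-6-ol, via epoxy bisphenol 7 (not isolated)
Conditions: Bu4NF (2.5 equiv), THF, 0 °C → rt; aq NH4Cl
Reagents that add atoms: none
Why: Fluoride removes both aryl silyl groups and the phenoxide ortho to the side chain opens the oxirane by 5-exo-tet SN2 attack at its less substituted carbon, so inversion turns the (R)-epoxide carbon into the (S)-configured C2 and releases the tertiary alcohol, base-mediated closure of this kind giving the dihydrofuran and not the chromanol.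

**Step 6**
Reactants: 8 (2S)-2-(2-hydroxypropan-2-yl)-5-(2-methyl-1,3-dioxolan-2-yl)-2,3-dihydro-1-benzofuran-6-ol
Product: 9 2-[(2S)-5-(2-methyl-1,3-dioxolan-2-yl)-6-(triisopropylsilyloxy)-2,3-dihydro-1-benzofuran-2-yl]propan-2-ol
Conditions: i-Pr3SiCl (1.2 equiv), imidazole, DMF, rt
Reagents that add atoms: triisopropylsilyl chloride, CC(C)[Si](Cl)(C(C)C)C(C)C
Why: Phenol-selective silylation (the hindered tertiary alcohol does not react with the bulky chlorosilane) gives an aryl silyl ether that should withstand silane, iridium, bicarbonate/peroxide and mild acid and that leaves at the end with buffered fluoride.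

**Step 7**
Reactants: 9 2-[(2S)-5-(2-methyl-1,3-dioxolan-2-yl)-6-(triisopropylsilyloxy)-2,3-dihydro-1-benzofuran-2-yl]propan-2-ol; 10 diethylsilane
Product: 11 diethyl{2-[(2S)-5-(2-methyl-1,3-dioxolan-2-yl)-6-(triisopropylsilyloxy)-2,3-dihydro-1-benzofuran-2-yl]propan-2-yloxy}silane
Conditions: Et2SiH2 (1.5 equiv), [Ir(cod)OMe]2 (0.5 mol%), THF, rt; volatiles removed in vacuo, crude used directly
Reagents that add atoms: none
Why: Iridium-catalysed dehydrogenative O-silylation of a tertiary alcohol with a dihydrosilane gives the monoalkoxy hydrosilane with loss of H2, and neither the ketal nor the aryl silyl ether reacts with Si–H.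

**Step 8**
Reactants: 11 diethyl{2-[(2S)-5-(2-methyl-1,3-dioxolan-2-yl)-6-(triisopropylsilyloxy)-2,3-dihydro-1-benzofuran-2-yl]propan-2-yloxy}silane
Product: 12 cis-fused oxasilolane: 2,2-diethyl-5,5-dimethyl-1,2-oxasilolane whose C3–C4 bond is the C3–C2 bond of 5-(2-methyl-1,3-dioxolan-2-yl)-6-(triisopropylsilyloxy)-2,3-dihydro-1-benzofuran (Si on C3, CMe2 on C2; 2R,3R in benzofuran numbering)
Conditions: [Ir(cod)OMe]2 (2 mol%), 3,4,7,8-tetramethyl-1,10-phenanthroline (5 mol%), norbornene (1.5 equiv), THF, 120 °C, sealed tube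
Reagents that add atoms: none
Why: Proposed new method: Si–H oxidative addition to the phenanthroline-ligated iridium centre (norbornene takes up the hydrogen as norbornane) gives an iridium silyl that cleaves the C3–H bond on the face of the tethered silicon through a six-membered iridacycle, and C–Si reductive elimination then closes the ring with retention at carbon. The closest known reaction type is the alcohol-directed gamma-C–H silylation of diethylhydrosilyl ethers with this catalyst, established for primary and unactivated secondary alkyl C–H bonds and followed by Tamao–Fleming oxidation to 1,3-diols; a benzylic ring methylene beside an aryloxy-bearing carbon has not been shown. The 1,2-oxasilolane (Si, O, C1', C2, C3) closes by intramolecular Si–C3 bond formation as a five-membered ring annulated on the C2–C3 bond, and on the nearly planar dihydrofuran only the cis fusion is geometrically possible. The new C3 stereocentre is therefore dictated by the existing C2 stereocentre, because silicon, held by the three-atom tether O–C1'–C2, can reach only the C3–H cis to the side chain. The step needs site selectivity, which ring size secures (a methyl C–H would give a four-membered and the aryl C4–H a seven-membered silacycle), while both aryl C–H bonds are flanked by two substituents and so resist intermolecular silylation, and the ketal keeps the carbonyl from being hydrosilylated.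

**Step 9**
Reactants: 12 cis-fused oxasilolane
Product: 14 1-[(2S,3R)-3-hydroxy-2-(2-hydroxypropan-2-yl)-6-(triisopropylsilyloxy)-2,3-dihydro-1-benzofuran-5-yl]ethan-1-one, via ketal diol 13 (not isolated)
Conditions: 30% aq H2O2, KHCO3, THF/MeOH, 50 °C; aq Na2S2O3, 0 °C; then aq citric acid to pH 3, rt, 15 min; NaHCO3
Reagents that add atoms: hydrogen peroxide, OO; water, O
Why: Tamao–Fleming oxidation (hydroperoxide adds to silicon and C3 migrates to oxygen with retention, so the C3 hydroxyl stays cis to the side chain, the roughly 120° Si–C3–C2–O1 torsion of the flat ring disfavouring beta-elimination of the aryloxide), after which brief mild acid hydrolyses the electron-rich aryl ketal far faster than it can ionise the benzylic alcohol, so that the acetyl group deactivates the ring for all later steps.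

**Step 10**
Reactants: 14 1-[(2S,3R)-3-hydroxy-2-(2-hydroxypropan-2-yl)-6-(triisopropylsilyloxy)-2,3-dihydro-1-benzofuran-5-yl]ethan-1-one; 15 angelic acid, (2Z)-2-methylbut-2-enoic acid
Product: 17 (2S,3R)-5-acetyl-2-(2-hydroxypropan-2-yl)-6-(triisopropylsilyloxy)-2,3-dihydro-1-benzofuran-3-yl (2Z)-2-methylbut-2-enoate, via angelic 2,4,6-trichlorobenzoic anhydride 16 (not isolated)
Conditions: 15 (1.5 equiv), 2,4,6-trichlorobenzoyl chloride, Et3N, toluene, rt; then 14, 80 °C
Reagents that add atoms: 2,4,6-trichlorobenzoyl chloride, O=C(Cl)c1c(Cl)cc(Cl)cc1Cl (its atoms stay in 16 only)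
Why: Yamaguchi-type esterification through the preformed mixed anhydride without a nucleophilic catalyst acylates the secondary C3 hydroxyl at the less hindered angeloyl carbonyl (the tertiary alcohol is inert), is the established way to make angelates without Z-to-E isomerisation, and leaves the C3 configuration untouched because only the O–H bond reacts.

**Step 11**
Reactants: 17 (2S,3R)-5-acetyl-2-(2-hydroxypropan-2-yl)-6-(triisopropylsilyloxy)-2,3-dihydro-1-benzofuran-3-yl (2Z)-2-methylbut-2-enoate
Product: 18 (2R,3R)-5-acetyl-2-(prop-1-en-2-yl)-6-(triisopropylsilyloxy)-2,3-dihydro-1-benzofuran-3-yl (2Z)-2-methylbut-2-enoate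
Conditions: Burgess reagent (methyl N-(triethylammoniosulfonyl)carbamate, 2 equiv), toluene, 50 °C
Reagents that add atoms: none
Why: Burgess dehydration of a tertiary methyl carbinol by syn elimination should take one of the six methyl hydrogens in preference to the single C2–H on the oxygen-bearing carbon, as in known dehydrations of hydroxyisopropyl-dihydrobenzofurans to isopropenyl compounds, and its neutral conditions spare the benzylic ester and the angelate geometry.

**Step 12**
Reactants: 18 (2R,3R)-5-acetyl-2-(prop-1-en-2-yl)-6-(triisopropylsilyloxy)-2,3-dihydro-1-benzofuran-3-yl (2Z)-2-methylbut-2-enoate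
Product: 19 (2R,3R)-5-acetyl-2-(3-hydroxyprop-1-en-2-yl)-6-(triisopropylsilyloxy)-2,3-dihydro-1-benzofuran-3-yl (2Z)-2-methylbut-2-enoate
Conditions: SeO2 (0.5 equiv), t-BuOOH (5.5 M in decane, 3 equiv), CH2Cl2, rt
Reagents that add atoms: selenium dioxide, O=[Se]=O; tert-butyl hydroperoxide, CC(C)(C)OO
Why: Riley-type allylic oxidation (ene reaction of SeO2 at the terminal CH2, then 2,3-sigmatropic shift) hydroxylates the only methyl group of the 1,1-disubstituted alkene, methyl C–H being preferred over the methine C2–H, while the conjugated electron-poor angelate alkene and the aryl methyl ketone react far more slowly at room temperature.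

**Step 13**
Reactants: 19 (2R,3R)-5-acetyl-2-(3-hydroxyprop-1-en-2-yl)-6-(triisopropylsilyloxy)-2,3-dihydro-1-benzofuran-3-yl (2Z)-2-methylbut-2-enoate
Product: 20 (2R,3R)-2-[3-(acetyloxy)prop-1-en-2-yl]-5-acetyl-6-(triisopropylsilyloxy)-2,3-dihydro-1-benzofuran-3-yl (2Z)-2-methylbut-2-enoate
Conditions: Ac2O, pyridine, CH2Cl2, 0 °C → rt
Reagents that add atoms: acetic anhydride, CC(=O)OC(C)=O
Why: Standard acetylation of the only free hydroxyl, a primary allylic alcohol, under conditions that do not isomerise the angelate.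

**Step 14**
Reactants: 20 (2R,3R)-2-[3-(acetyloxy)prop-1-en-2-yl]-5-acetyl-6-(triisopropylsilyloxy)-2,3-dihydro-1-benzofuran-3-yl (2Z)-2-methylbut-2-enoate
Product: 21 (2R,3R)-2-[3-(acetyloxy)prop-1-en-2-yl]-5-acetyl-6-hydroxy-2,3-dihydro-1-benzofuran-3-yl (2Z)-2-methylbut-2-enoate (target)
Conditions: Bu4NF (1.2 equiv), AcOH (1.5 equiv), THF, 0 °C
Reagents that add atoms: none
Why: Fluoride cleaves the aryl silyl ether, made labile by the ortho acetyl group, and the acetic acid buffer keeps the freed phenol protonated, so the acetate, the angelate and the benzylic C3–O bond (which a phenoxide could expel through a quinone methide) are not endangered and no stereocentre is touched.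

**Compound list**
1 | 2,4-dihydroxyacetophenone | CC(=O)c1ccc(O)cc1O | starting material
2 | 2-methylbut-3-en-2-ol | C=CC(C)(C)O | starting material
3 | 1-[2,4-dihydroxy-5-(3-methylbut-2-en-1-yl)phenyl]ethan-1-one | CC(=O)c1cc(CC=C(C)C)c(O)cc1O | intermediate
4 | 1-[2,4-bis(tert-butyldimethylsilyloxy)-5-(3-methylbut-2-en-1-yl)phenyl]ethan-1-one | CC(=O)c1cc(CC=C(C)C)c(O[Si](C)(C)C(C)(C)C)cc1O[Si](C)(C)C(C)(C)C | intermediate
5 | 2-[2,4-bis(tert-butyldimethylsilyloxy)-5-(3-methylbut-2-en-1-yl)phenyl]-2-methyl-1,3-dioxolane | CC(C)=CCc1cc(C2(C)OCCO2)c(O[Si](C)(C)C(C)(C)C)cc1O[Si](C)(C)C(C)(C)C | intermediate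
6 | 2-[2,4-bis(tert-butyldimethylsilyloxy)-5-{[(2R)-3,3-dimethyloxiran-2-yl]methyl}phenyl]-2-methyl-1,3-dioxolane | CC1(C)O[C@@H]1Cc1cc(C2(C)OCCO2)c(O[Si](C)(C)C(C)(C)C)cc1O[Si](C)(C)C(C)(C)C | intermediate
7 | 4-{[(2R)-3,3-dimethyloxiran-2-yl]methyl}-6-(2-methyl-1,3-dioxolan-2-yl)benzene-1,3-diol (present as its tetrabutylammonium phenoxide) | CC1(C)O[C@@H]1Cc1cc(C2(C)OCCO2)c(O)cc1O | intermediate
8 | (2S)-2-(2-hydroxypropan-2-yl)-5-(2-methyl-1,3-dioxolan-2-yl)-2,3-dihydro-1-benzofuran-6-ol | CC(C)(O)[C@@H]1Cc2cc(C3(C)OCCO3)c(O)cc2O1 | intermediate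
9 | 2-[(2S)-5-(2-methyl-1,3-dioxolan-2-yl)-6-(triisopropylsilyloxy)-2,3-dihydro-1-benzofuran-2-yl]propan-2-ol | CC(C)(O)[C@@H]1Cc2cc(C3(C)OCCO3)c(O[Si](C(C)C)(C(C)C)C(C)C)cc2O1 | intermediate
10 | diethylsilane | CC[SiH2]CC | starting material
11 | diethyl{2-[(2S)-5-(2-methyl-1,3-dioxolan-2-yl)-6-(triisopropylsilyloxy)-2,3-dihydro-1-benzofuran-2-yl]propan-2-yloxy}silane | CC[SiH](CC)OC(C)(C)[C@@H]1Cc2cc(C3(C)OCCO3)c(O[Si](C(C)C)(C(C)C)C(C)C)cc2O1 | intermediate
12 | cis-fused 2,2-diethyl-5,5-dimethyl-1,2-oxasilolane on C2–C3 of 5-(2-methyl-1,3-dioxolan-2-yl)-6-(triisopropylsilyloxy)-2,3-dihydro-1-benzofuran (Si on C3; 2R,3R) | CC[Si]1(CC)OC(C)(C)[C@H]2Oc3cc(O[Si](C(C)C)(C(C)C)C(C)C)c(C4(C)OCCO4)cc3[C@@H]12 | intermediate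
13 | (2S,3R)-2-(2-hydroxypropan-2-yl)-5-(2-methyl-1,3-dioxolan-2-yl)-6-(triisopropylsilyloxy)-2,3-dihydro-1-benzofuran-3-ol | CC(C)(O)[C@H]1Oc2cc(O[Si](C(C)C)(C(C)C)C(C)C)c(C3(C)OCCO3)cc2[C@H]1O | intermediate
14 | 1-[(2S,3R)-3-hydroxy-2-(2-hydroxypropan-2-yl)-6-(triisopropylsilyloxy)-2,3-dihydro-1-benzofuran-5-yl]ethan-1-one | CC(C)(O)[C@H]1Oc2cc(O[Si](C(C)C)(C(C)C)C(C)C)c(C(C)=O)cc2[C@H]1O | intermediate
15 | angelic acid, (2Z)-2-methylbut-2-enoic acid | C/C=C(/C)C(=O)O | starting material
16 | angelic 2,4,6-trichlorobenzoic anhydride | C/C=C(/C)C(=O)OC(=O)c1c(Cl)cc(Cl)cc1Cl | intermediate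
17 | (2S,3R)-5-acetyl-2-(2-hydroxypropan-2-yl)-6-(triisopropylsilyloxy)-2,3-dihydro-1-benzofuran-3-yl (2Z)-2-methylbut-2-enoate | CC(C)(O)[C@H]1Oc2cc(O[Si](C(C)C)(C(C)C)C(C)C)c(C(C)=O)cc2[C@H]1OC(=O)/C(C)=C\C | intermediate
18 | (2R,3R)-5-acetyl-2-(prop-1-en-2-yl)-6-(triisopropylsilyloxy)-2,3-dihydro-1-benzofuran-3-yl (2Z)-2-methylbut-2-enoate | C=C(C)[C@H]1Oc2cc(O[Si](C(C)C)(C(C)C)C(C)C)c(C(C)=O)cc2[C@H]1OC(=O)/C(C)=C\C | intermediate
19 | (2R,3R)-5-acetyl-2-(3-hydroxyprop-1-en-2-yl)-6-(triisopropylsilyloxy)-2,3-dihydro-1-benzofuran-3-yl (2Z)-2-methylbut-2-enoate | C=C(CO)[C@H]1Oc2cc(O[Si](C(C)C)(C(C)C)C(C)C)c(C(C)=O)cc2[C@H]1OC(=O)/C(C)=C\C | intermediate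
20 | (2R,3R)-2-[3-(acetyloxy)prop-1-en-2-yl]-5-acetyl-6-(triisopropylsilyloxy)-2,3-dihydro-1-benzofuran-3-yl (2Z)-2-methylbut-2-enoate | C=C(COC(C)=O)[C@H]1Oc2cc(O[Si](C(C)C)(C(C)C)C(C)C)c(C(C)=O)cc2[C@H]1OC(=O)/C(C)=C\C | intermediate
21 | (2R,3R)-2-[3-(acetyloxy)prop-1-en-2-yl]-5-acetyl-6-hydroxy-2,3-dihydro-1-benzofuran-3-yl (2Z)-2-methylbut-2-enoate | C=C(COC(C)=O)[C@H]1Oc2cc(O)c(C(C)=O)cc2[C@H]1OC(=O)/C(C)=C\C | target

**Step count and risks**
Total: 14 steps. Longest linear sequence: 14 steps (from 1; the route is fully linear).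

Steps most likely to fail:

1. Step 8 (the one step beyond established scope). The iridium silyl may fail to cleave the hindered benzylic C3–H bond at a useful rate, so that redistribution at silicon, loss of the silyl ether or slow intermolecular arene silylation takes over. Fallback with known chemistry, from 9 back to 14: 9 would be treated with 2,2,2-trifluoroethyl isocyanate (CuCl, DMF) to give the carbamate F1. N-Bromination with acetyl hypobromite (from PhI(OAc)2 and Br2) would give the N-bromocarbamate F2. Irradiation with a fluorescent lamp in PhCF3 with CBr4 would pass the bromine to C3 by a Hofmann–Löffler–Freytag-type 1,6-hydrogen transfer, giving the benzylic bromide F3. Ag2CO3 in CH2Cl2 would close the cis-fused cyclic iminocarbonate F4, aqueous acetic acid would hydrolyse both the imine and the ketal to the cyclic carbonate F5, and brief K2CO3 in MeOH at 0 °C would release diol 14. The six-membered ring again forces the C3 oxygen cis to the side chain, and the sequence also avoids the C–Si oxidation of step 9.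

2. Step 12. The ene reaction of the oxygen-deactivated alkene may be slow, with over-oxidation of the allylic alcohol to the enal and competing oxidation of the angelate methyl groups or alpha to the aryl ketone. Fallback, from 18 back to 20: selenium-catalysed ene-type allylic chlorination with N-chlorosuccinimide and catalytic PhSeCl in CH2Cl2 would give the allylic chloride F6, and displacement with CsOAc in DMF at rt would give acetate 20 directly, which makes step 13 unnecessary.

3. Step 1. The Friedel–Crafts alkylation may show poor regiocontrol (attack at C3, O-alkylation, double prenylation) and acid-promoted cyclisation of the product onto the neighbouring phenol. Fallback, from 1 back to 4: bromination with N-bromosuccinimide in MeCN at 0 °C, para to the chelated hydroxyl, would give 1-(5-bromo-2,4-dihydroxyphenyl)ethan-1-one F7; silylation as in step 2 would give the bis(silyl ether) F8; Stille coupling with tributyl(3-methylbut-2-en-1-yl)stannane (Pd(PPh3)4, DMF, 90 °C) would place the prenyl group, through its primary carbon, on the carbon that carried bromine and return to 4.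

**Further compounds**
F1 | step 8 | 2-[(2S)-5-(2-methyl-1,3-dioxolan-2-yl)-6-(triisopropylsilyloxy)-2,3-dihydro-1-benzofuran-2-yl]propan-2-yl N-(2,2,2-trifluoroethyl)carbamate | CC(C)(OC(=O)NCC(F)(F)F)[C@@H]1Cc2cc(C3(C)OCCO3)c(O[Si](C(C)C)(C(C)C)C(C)C)cc2O1
F2 | step 8 | 2-[(2S)-5-(2-methyl-1,3-dioxolan-2-yl)-6-(triisopropylsilyloxy)-2,3-dihydro-1-benzofuran-2-yl]propan-2-yl N-bromo-N-(2,2,2-trifluoroethyl)carbamate | CC(C)(OC(=O)N(Br)CC(F)(F)F)[C@@H]1Cc2cc(C3(C)OCCO3)c(O[Si](C(C)C)(C(C)C)C(C)C)cc2O1
F3 | step 8 | 2-[(2R)-3-bromo-5-(2-methyl-1,3-dioxolan-2-yl)-6-(triisopropylsilyloxy)-2,3-dihydro-1-benzofuran-2-yl]propan-2-yl N-(2,2,2-trifluoroethyl)carbamate (C3 not controlled) | CC(C)(OC(=O)NCC(F)(F)F)[C@H]1Oc2cc(O[Si](C(C)C)(C(C)C)C(C)C)c(C3(C)OCCO3)cc2C1Br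
F4 | step 8 | cis-fused six-membered cyclic N-(2,2,2-trifluoroethyl)iminocarbonate spanning O–C1' and O–C3 of ketal diol 13 (2S,3R) | FC(F)(F)CN=C1OC(C)(C)[C@H]2Oc3cc(O[Si](C(C)C)(C(C)C)C(C)C)c(C4(C)OCCO4)cc3[C@H]2O1
F5 | step 8 | cis-fused six-membered cyclic carbonate of diol 14 (2S,3R) | O=C1OC(C)(C)[C@H]2Oc3cc(O[Si](C(C)C)(C(C)C)C(C)C)c(C(C)=O)cc3[C@H]2O1
F6 | step 12 | (2R,3R)-5-acetyl-2-(3-chloroprop-1-en-2-yl)-6-(triisopropylsilyloxy)-2,3-dihydro-1-benzofuran-3-yl (2Z)-2-methylbut-2-enoate | C=C(CCl)[C@H]1Oc2cc(O[Si](C(C)C)(C(C)C)C(C)C)c(C(C)=O)cc2[C@H]1OC(=O)/C(C)=C\C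
F7 | step 1 | 1-(5-bromo-2,4-dihydroxyphenyl)ethan-1-one | CC(=O)c1cc(Br)c(O)cc1O
F8 | step 1 | 1-[5-bromo-2,4-bis(tert-butyldimethylsilyloxy)phenyl]ethan-1-one | CC(=O)c1cc(Br)c(O[Si](C)(C)C(C)(C)C)cc1O[Si](C)(C)C(C)(C)C
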